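**Plan**

Retrosynthesis: cut the acetate O–acyl bond, then the lactone O1–C2 bond (butenolide ← 5-hydroxybutenolide ← open-chain 4-oxo-2-enoate), then the ring C3–C4 bond (aldol bond between a fatty acyl α-carbon and the ketone carbon of a pyruvate), and last the C3'–C4' bond of the hexadecan-2-yl side chain (acetylide plus epoxide).
Enabling feature: ring atoms C5 and C4 together with the side chain are one 17-oxygenated C18 fatty acyl unit, and C3, its methyl group and C2 are one pyruvate unit, so a single aldol bond joins all five ring carbons with the methyl and the chain already on the right carbons.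
Forward order: the chain is assembled first (epoxide opening, alkyne zipper, oxidation to the S-ethyl thioester), the C3–C4 bond follows, and the thioester carbon alone is reduced to the aldehyde. The only ring then closes by O1–C2 lactonisation at that oxidation level, C5 is reduced to CH2 and the ring recloses.
Stereochemistry: the single stereocentre (S) is bought with (S)-propylene oxide and no bond to it is broken afterwards; the two centres made in the aldol step are erased on dehydration, and the ring fixes the geometry of the tetrasubstituted alkene.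

Key step: step 7

Remark: 14 and 15 are carried as diastereomer mixtures at the two aldol centres, 16 as an E/Z mixture and 17 as both epimers at the lactol carbon; none of these elements survives in 20.

**Route**

Step 1
Reactants: 1 1-pentadecyne; 2 (S)-propylene oxide [(2S)-2-methyloxirane]
Product: 4 (2S)-octadec-4-yn-2-ol, via lithium pentadec-1-yn-1-ide 3 (not isolated)
Conditions: n-BuLi, THF, −78 → 0 °C; then 2, DMPU, 0 °C → rt; H2O
Reagents that add atoms: none
Why: Alkynylation of a terminal epoxide, in which the lithium acetylide opens the oxirane by SN2 attack at the unsubstituted CH2, so the C–O bond at the stereocentre is untouched and the S configuration of 2 is carried into 4.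

Step 2
Reactants: 4 (2S)-octadec-4-yn-2-ol
Product: 5 (2S)-octadec-17-yn-2-ol
Conditions: KH, H2N(CH2)3NH2, rt; then 4, 0 °C → rt; H2O
Reagents that add atoms: none
Why: Alkyne zipper isomerisation, in which potassium 3-aminopropylamide moves the triple bond by successive propargyl–allenyl proton shifts to the chain end, where irreversible formation of the terminal acetylide pulls the equilibrium, while the carbinol carbon, present as its alkoxide, is not deprotonated and should keep its configuration.

Step 3
Reactants: 5 (2S)-octadec-17-yn-2-ol
Product: 6 tert-butyldimethyl{[(2S)-octadec-17-yn-2-yl]oxy}silane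
Conditions: TBSCl, imidazole, DMF, rt
Reagents that add atoms: tert-butyldimethylsilyl chloride, CC(C)(C)[Si](C)(C)Cl
Why: Standard imidazole-promoted silylation of a secondary alcohol, giving an ether that should survive the borane, chlorite, carbodiimide and TiCl4 steps and be cleaved by the aqueous acid of step 9.

Step 4
Reactants: 6 tert-butyldimethyl{[(2S)-octadec-17-yn-2-yl]oxy}silane
Product: 8 (17S)-17-[(tert-butyldimethylsilyl)oxy]octadecanal, via (E)-alkenyldicyclohexylborane 7 (not isolated)
Conditions: Cy2BH (from BH3·SMe2 and cyclohexene), THF, 0 °C → rt; then 30% H2O2, Na2HPO4/NaH2PO4 buffer (pH 8), 0 °C → rt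
Reagents that add atoms: hydrogen peroxide, OO
Why: Anti-Markovnikov hydroboration of a terminal alkyne with a hindered dialkylborane stops at the alkenylborane, and buffered peroxide oxidation gives the enol and hence the aldehyde without harming the silyl ether.

Step 5
Reactants: 8 (17S)-17-[(tert-butyldimethylsilyl)oxy]octadecanal
Product: 9 (17S)-17-[(tert-butyldimethylsilyl)oxy]octadecanoic acid
Conditions: NaClO2, NaH2PO4, 2-methyl-2-butene, t-BuOH/H2O, rt
Reagents that add atoms: sodium chlorite, [Na+].[O-]Cl=O
Why: Pinnick oxidation, in which chlorous acid converts the aldehyde into the acid in a weakly acidic buffer that a secondary TBS ether tolerates, with the alkene scavenging hypochlorous acid.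

Step 6
Reactants: 9 (17S)-17-[(tert-butyldimethylsilyl)oxy]octadecanoic acid; 10 ethanethiol
Product: 11 S-ethyl (17S)-17-[(tert-butyldimethylsilyl)oxy]octadecanethioate
Conditions: 10, DCC, DMAP (cat.), CH2Cl2, 0 °C → rt
Reagents that add atoms: none
Why: Steglich thioesterification, in which the carbodiimide activates the acid and DMAP relays the acyl group to the thiol under neutral conditions.

Step 7
Reactants: 11 S-ethyl (17S)-17-[(tert-butyldimethylsilyl)oxy]octadecanethioate; 12 methyl pyruvate
Product: 14 S-ethyl (17S)-17-[(tert-butyldimethylsilyl)oxy]-2-(2-hydroxy-1-methoxy-1-oxopropan-2-yl)octadecanethioate (diastereomer mixture), via trichlorotitanium enolate 13 (not isolated)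
Conditions: TiCl4, Et3N, CH2Cl2, −78 °C; then 12, −78 °C; H2O
Reagents that add atoms: none
Why: TiCl4 binds the thioester carbonyl and Et3N removes the now acidic α-proton (soft enolisation), giving the trichlorotitanium enolate 13, whose α-carbon adds to the ketone carbonyl of 12 through a closed, titanium-bridged transition state and so forms the C3–C4 bond of the future ring. The closest known reaction type is the titanium-mediated crossed aldol addition of ester and thioester enolates to ketones and 2-oxo esters, the citramalate-type construction used for alkyl methyl maleic anhydrides. No ring is closed in this step. Two stereocentres arise (the thioester α-carbon and the tertiary carbinol); the remote C17 centre exerts no control, the adduct is taken on as a diastereomer mixture, and both centres become sp2 in step 9. The step needs chemoselectivity only: the thioester is enolised in preference to the pyruvate because it alone is complexed to TiCl4 before 12 is added and its weakly basic titanium enolate should not deprotonate 12 at −78 °C, and attack goes to the ketone and not to the ester carbonyl of 12 because the ketone is the more electrophilic, titanium-chelated carbonyl of the 1,2-dicarbonyl unit. The thioester of 14 beside the oxo ester keeps the two carboxyl carbons distinguishable, which step 8 relies on.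

Step 8
Reactants: 14 S-ethyl (17S)-17-[(tert-butyldimethylsilyl)oxy]-2-(2-hydroxy-1-methoxy-1-oxopropan-2-yl)octadecanethioate
Product: 15 methyl (18S)-18-[(tert-butyldimethylsilyl)oxy]-3-formyl-2-hydroxy-2-methylnonadecanoate (diastereomer mixture)
Conditions: Et3SiH, Pd/C (10% palladium metal on carbon), acetone, rt
Reagents that add atoms: none
Why: Fukuyama reduction, in which zerovalent palladium inserts into the acyl–sulfur bond and the acylpalladium thiolate is reduced by the silane to the aldehyde, while the methyl ester, the tertiary alcohol and the silyl ether are inert under these neutral conditions, so only the fatty-acid carbon changes oxidation level.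

Step 9
Reactants: 15 methyl (18S)-18-[(tert-butyldimethylsilyl)oxy]-3-formyl-2-hydroxy-2-methylnonadecanoate
Product: 17 5-hydroxy-4-[(15S)-15-hydroxyhexadecyl]-3-methylfuran-2(5H)-one (both C5 epimers), via 4-oxo-2-enoate 16 (not isolated)
Conditions: morpholinium chloride, 1,4-dioxane/H2O, 95 °C; then 3 M HCl (aq), 60 °C
Reagents that add atoms: water, O
Why: Amine-salt-mediated aldol dehydration with pseudo-acid lactonisation, in which the enamine of the β-hydroxy aldehyde expels water (E1cB-type, the C4–H being acidic only while C5 is a carbonyl) to give 16, its E and Z forms interconvert through the dienamine, only the Z form is drained by attack of the aldehyde hydrate on the neighbouring ester (5-exo-trig, loss of methanol) as in the classical route from glyoxylic acid and aldehydes to 5-hydroxybutenolides, and the final aqueous HCl hydrolyses any 5-morpholino derivative and cleaves the TBS ether without touching the C–O bond of the stereocentre.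

Step 10
Reactants: 17 5-hydroxy-4-[(15S)-15-hydroxyhexadecyl]-3-methylfuran-2(5H)-one
Product: 19 4-[(15S)-15-hydroxyhexadecyl]-3-methylfuran-2(5H)-one, via sodium (Z)-4-hydroxy-2-enoate 18 (not isolated)
Conditions: NaBH4, EtOH/H2O, 0 °C; then 2 M HCl (aq) to pH 1, rt
Reagents that add atoms: none
Why: Borohydride reduction of a 5-hydroxybutenolide, in which the pseudo-acid opens in the basic medium to the (Z)-formyl carboxylate, hydride reduces the aldehyde to 18, and acidification closes the lactone again (5-exo-trig) to the butenolide, the hindered tetrasubstituted alkene being left alone.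

Step 11
Reactants: 19 4-[(15S)-15-hydroxyhexadecyl]-3-methylfuran-2(5H)-one
Product: 20 (2S)-16-(4-methyl-5-oxo-2,5-dihydrofuran-3-yl)hexadecan-2-yl acetate
Conditions: Ac2O, pyridine, DMAP (cat.), CH2Cl2, rt
Reagents that add atoms: acetic anhydride, CC(=O)OC(C)=O
Why: DMAP-catalysed O-acetylation of the secondary alcohol, which reacts only at the O–H bond and therefore retains the S configuration, under conditions the butenolide tolerates.

**Compound list**

1 | 1-pentadecyne | C#CCCCCCCCCCCCCC | starting material
2 | (S)-propylene oxide [(2S)-2-methyloxirane] | C[C@H]1CO1 | starting material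
3 | lithium pentadec-1-yn-1-ide (not isolated) | [Li]C#CCCCCCCCCCCCCC | intermediate
4 | (2S)-octadec-4-yn-2-ol | C[C@H](O)CC#CCCCCCCCCCCCCC | intermediate
5 | (2S)-octadec-17-yn-2-ol | C[C@H](O)CCCCCCCCCCCCCCC#C | intermediate
6 | tert-butyldimethyl{[(2S)-octadec-17-yn-2-yl]oxy}silane | C[C@H](O[Si](C)(C)C(C)(C)C)CCCCCCCCCCCCCCC#C | intermediate
7 | [(1E,17S)-17-[(tert-butyldimethylsilyl)oxy]octadec-1-en-1-yl]dicyclohexylborane (not isolated) | C[C@H](O[Si](C)(C)C(C)(C)C)CCCCCCCCCCCCCC/C=C/B(C1CCCCC1)C1CCCCC1 | intermediate
8 | (17S)-17-[(tert-butyldimethylsilyl)oxy]octadecanal | C[C@H](O[Si](C)(C)C(C)(C)C)CCCCCCCCCCCCCCCC=O | intermediate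
9 | (17S)-17-[(tert-butyldimethylsilyl)oxy]octadecanoic acid | C[C@H](O[Si](C)(C)C(C)(C)C)CCCCCCCCCCCCCCCC(=O)O | intermediate
10 | ethanethiol | CCS | starting material
11 | S-ethyl (17S)-17-[(tert-butyldimethylsilyl)oxy]octadecanethioate | CCSC(=O)CCCCCCCCCCCCCCC[C@H](C)O[Si](C)(C)C(C)(C)C | intermediate
12 | methyl pyruvate | CC(=O)C(=O)OC | starting material
13 | trichlorotitanium enolate of 11 (not isolated) | CCSC(O[Ti](Cl)(Cl)Cl)=CCCCCCCCCCCCCCC[C@H](C)O[Si](C)(C)C(C)(C)C | intermediate
14 | S-ethyl (17S)-17-[(tert-butyldimethylsilyl)oxy]-2-(2-hydroxy-1-methoxy-1-oxopropan-2-yl)octadecanethioate (diastereomer mixture) | CCSC(=O)C(CCCCCCCCCCCCCC[C@H](C)O[Si](C)(C)C(C)(C)C)C(C)(O)C(=O)OC | intermediate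
15 | methyl (18S)-18-[(tert-butyldimethylsilyl)oxy]-3-formyl-2-hydroxy-2-methylnonadecanoate (diastereomer mixture) | O=CC(CCCCCCCCCCCCCC[C@H](C)O[Si](C)(C)C(C)(C)C)C(C)(O)C(=O)OC | intermediate
16 | methyl (18S)-18-[(tert-butyldimethylsilyl)oxy]-3-formyl-2-methylnonadec-2-enoate (E/Z mixture; not isolated) | O=CC(CCCCCCCCCCCCCC[C@H](C)O[Si](C)(C)C(C)(C)C)=C(C)C(=O)OC | intermediate
17 | 5-hydroxy-4-[(15S)-15-hydroxyhexadecyl]-3-methylfuran-2(5H)-one (both C5 epimers) | O=C1OC(O)C(CCCCCCCCCCCCCC[C@H](C)O)=C1C | intermediate
18 | sodium (2Z)-4-hydroxy-3-[(15S)-15-hydroxyhexadecyl]-2-methylbut-2-enoate (not isolated) | [Na+].[O-]C(=O)/C(C)=C(\CO)CCCCCCCCCCCCCC[C@H](C)O | intermediate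
19 | 4-[(15S)-15-hydroxyhexadecyl]-3-methylfuran-2(5H)-one | C[C@H](O)CCCCCCCCCCCCCCC1=C(C)C(=O)OC1 | intermediate
20 | (2S)-16-(4-methyl-5-oxo-2,5-dihydrofuran-3-yl)hexadecan-2-yl acetate | CC(=O)O[C@@H](C)CCCCCCCCCCCCCCC1=C(C)C(=O)OC1 | target

**Count and risks**

Total step count: 11. Longest linear sequence: 11 steps (1 and 2 to 20; the route is fully linear).

Steps most likely to fail:

1. Step 9. What may go wrong: retro-aldol fragmentation of the β-hydroxy aldehyde may outrun loss of water, the E-configured enal may isomerise too slowly to be drained into the ring, or hydrate-assisted cleavage of the ester may stall. Fallback (reduce first, close the ring, then dehydrate): 15 is reduced with NaBH4 in MeOH at −20 °C to methyl (18S)-18-[(tert-butyldimethylsilyl)oxy]-2-hydroxy-3-(hydroxymethyl)-2-methylnonadecanoate F1, which is not isolated and is closed with PPTS in warm toluene to 4-[(15S)-15-[(tert-butyldimethylsilyl)oxy]hexadecyl]-3-hydroxy-3-methyldihydrofuran-2(3H)-one F2. SOCl2/pyridine in CH2Cl2 should dehydrate F2 to 4-[(15S)-15-[(tert-butyldimethylsilyl)oxy]hexadecyl]-3-methylfuran-2(5H)-one F3 together with its exocyclic isomer 4-[(15S)-15-[(tert-butyldimethylsilyl)oxy]hexadecyl]-3-methylidenedihydrofuran-2(3H)-one F4. Because C4–H of the lactone is not acidic, base cannot move the exocyclic double bond; a rhodium hydride generated from catalytic RhCl3·3H2O in hot ethanol should isomerise F4 into F3. HF·pyridine in THF then removes the silyl group, and the route is rejoined at 19, with steps 9 and 10 bypassed.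

2. Step 7. What may go wrong: proton transfer to, or self-condensation of, the enolisable pyruvate under TiCl4/Et3N, incomplete enolisation of the thioester, or retro-aldol cleavage on work-up. Fallback (preformed enolate equivalent instead of in-flask enolisation): 11 is converted with LiN(i-Pr)2 and Me3SiCl in THF at −78 °C into {[(17S)-17-[(tert-butyldimethylsilyl)oxy]-1-(ethylsulfanyl)octadec-1-en-1-yl]oxy}trimethylsilane F5, which is isolated and added to 12 with TiCl4 in CH2Cl2 at −78 °C (Mukaiyama aldol, no amine base present). The same C3–C4 bond forms and the route is rejoined at 14.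

3. Step 8. What may go wrong: retro-aldol cleavage or uncontrolled dehydration of the β-hydroxy aldehyde during reduction and isolation, or O-silylation of the tertiary alcohol by the silane. Fallback (water is lost before the reduction, so no β-hydroxy aldehyde is handled): 14 is mesylated with MsCl/Et3N in CH2Cl2 at 0 °C to S-ethyl (17S)-17-[(tert-butyldimethylsilyl)oxy]-2-[2-(methanesulfonyloxy)-1-methoxy-1-oxopropan-2-yl]octadecanethioate F6. Without isolation, DBU is added and E1cB elimination through the thioester enolate should give methyl (18S)-18-[(tert-butyldimethylsilyl)oxy]-3-[(ethylsulfanyl)carbonyl]-2-methylnonadec-2-enoate F7 as an E/Z mixture. Fukuyama reduction of F7 (Et3SiH, Pd/C, acetone) then delivers the enal ester as an isolated compound, so the route is rejoined at 16, which is carried through the conditions of step 9.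

**Further compounds**

F1 | step 9 | methyl (18S)-18-[(tert-butyldimethylsilyl)oxy]-2-hydroxy-3-(hydroxymethyl)-2-methylnonadecanoate | OCC(CCCCCCCCCCCCCC[C@H](C)O[Si](C)(C)C(C)(C)C)C(C)(O)C(=O)OC
F2 | step 9 | 4-[(15S)-15-[(tert-butyldimethylsilyl)oxy]hexadecyl]-3-hydroxy-3-methyldihydrofuran-2(3H)-one | O=C1OCC(CCCCCCCCCCCCCC[C@H](C)O[Si](C)(C)C(C)(C)C)C1(C)O
F3 | step 9 | 4-[(15S)-15-[(tert-butyldimethylsilyl)oxy]hexadecyl]-3-methylfuran-2(5H)-one | C[C@H](O[Si](C)(C)C(C)(C)C)CCCCCCCCCCCCCCC1=C(C)C(=O)OC1
F4 | step 9 | 4-[(15S)-15-[(tert-butyldimethylsilyl)oxy]hexadecyl]-3-methylidenedihydrofuran-2(3H)-one | C=C1C(=O)OCC1CCCCCCCCCCCCCC[C@H](C)O[Si](C)(C)C(C)(C)C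
F5 | step 7 | {[(17S)-17-[(tert-butyldimethylsilyl)oxy]-1-(ethylsulfanyl)octadec-1-en-1-yl]oxy}trimethylsilane | CCSC(O[Si](C)(C)C)=CCCCCCCCCCCCCCC[C@H](C)O[Si](C)(C)C(C)(C)C
F6 | step 8 | S-ethyl (17S)-17-[(tert-butyldimethylsilyl)oxy]-2-[2-(methanesulfonyloxy)-1-methoxy-1-oxopropan-2-yl]octadecanethioate | CCSC(=O)C(CCCCCCCCCCCCCC[C@H](C)O[Si](C)(C)C(C)(C)C)C(C)(OS(C)(=O)=O)C(=O)OC
F7 | step 8 | methyl (18S)-18-[(tert-butyldimethylsilyl)oxy]-3-[(ethylsulfanyl)carbonyl]-2-methylnonadec-2-enoate | CCSC(=O)C(CCCCCCCCCCCCCC[C@H](C)O[Si](C)(C)C(C)(C)C)=C(C)C(=O)OC
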